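Add left-handed product and left-handed substrate first: that sum shows whether the left-handed side is closed.

| flask | left-handed substrate | right-handed substrate | coupling partner | racemization catalyst | added ligand | remark | time |
|---|---|---|---|---|---|---|---|
| beta | 1.1 M | 1.1 M | 1.2 equiv (fed, over 8.0 min) | 0.39 mol% | 5.1 mM | run made earlier; the fed solution adds 0.20 times the starting volume |  |
| theta | 1.1 M | 1.1 M | 1.9 equiv (fed, over 8.0 min) | 0.39 mol% | 5.1 mM | run made earlier; the fed solution adds 0.20 times the starting volume |  |
| eta | 1.1 M | 1.1 M | 2.5 equiv (fed, over 8.0 min) | 0.39 mol% | 10 mM | run made earlier; the fed solution adds 0.20 times the starting volume |  |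
| flask | 1.1 M | 1.1 M | 2.50 equiv (fed, over 8.0 min) | 0.39 mol% | 5.1 mM | the fed solution adds 0.20 times the starting volume | 2.5 h |

| run | time / min | left-handed product / % | left-handed substrate / % |
|---|---|---|---|
| beta | 6.00 | 6 | 43 |
| beta | 20.0 | 22 | 25 |
| beta | 30.0 | 29 | 20 |
| beta | 50.0 | 32 | 17 |
| beta | 60.0 | 31 | 14 |
| beta | 90.0 | 38 | 16 |
| theta | 6.00 | 9 | 41 |
| theta | 20.0 | 31 | 17 |
| theta | 30.0 | 38 | 18 |
| theta | 50.0 | 43 | 8 |
| theta | 60.0 | 45 | 7 |
| theta | 90.0 | 46 | 2 |
| eta | 20.0 | 36 | 10 |
| eta | 40.0 | 49 | 2 |
| eta | 50.0 | 48 | 2 |
| eta | 80.0 | 51 | 0 |
| eta | 90.0 | 49 | 2 |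

(standard deviation of a reading: 2 percentage points)

- amount of left-handed product in percent of the left-handed substrate and right-handed substrate together charged, at 15 min, 50 min and 2.5 h

The sum reads 48.0% in the theta run at 90.0 min and 51.0% in the eta run at 80.0 min. Each reading carries a scatter of 2 percentage points, and left-handed substrate was charged at 50.0%, so I read no crossing between hands within that scatter and leave racemization out of my reckoning. Two rates remain, the coupling of each hand with the same partner, and the partner cancels in their ratio.

In the beta run, 1.2 equiv of coupling partner is 60.0% of the charge. I take it as spent at 90.0 min. Left-handed product reads 38%, so 22.0% went to right-handed product, leaving 28.0% of right-handed substrate beside 16% of left-handed substrate. The logarithm of the fraction of left-handed substrate left, over that of right-handed substrate left, is the selectivity factor 1.97, a reading.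

In logarithms, left-handed substrate falling 100-fold means right-handed substrate falling 10.4-fold. So when the flask is down to 0.500% of left-handed substrate, coupling has used partner worth 94.7% of the two substrates together charged, less than the 125% of partner charged on that scale. Partner in the flask is therefore not the limiting reagent. The eta run, on the same partner dose with 10 mM of added ligand, reads 2% of left-handed substrate at 90.0 min, so I commit to 49.5% of left-handed product at 2.5 h.

The forecast calls this a “plain resolution capped at 50%” and gives 31%, 47.5% and 50%. Its last number is slightly above mine.

The flask gives 32.9%, 47.5% and 50.3%, so the forecast held.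

    racemization catalyst ⇌ dormant form (K = 0.530, k = 6.20 × 10⁻⁵ s⁻¹)
    racemization catalyst + added ligand ⇌ idle complex (K = 18000 L mol⁻¹, k = 1.10 L mol⁻¹ s⁻¹)
    coupling partner + left-handed substrate → left-handed product (k = 9.60 × 10⁻⁴ L mol⁻¹ s⁻¹)
    left-handed substrate + racemization catalyst ⇌ right-handed substrate + racemization catalyst, rate k4*[racemization catalyst]*[left-handed substrate] forward; the back reaction follows from the equilibrium constant (k = 0.0250 L mol⁻¹ s⁻¹)
    coupling partner + right-handed substrate → right-handed product (k = 4.80 × 10⁻⁴ L mol⁻¹ s⁻¹)

At 2.50 h the flask holds 0.132% of left-handed substrate beside 2.16% of right-handed substrate, and 1.97 times that ratio gives 0.120, while the partner used by left-handed coupling over right-handed coupling stands at 0.12. At that time left-handed substrate in the flask couples 100 times as fast as it enters the forward racemization step alone, and the net turnover of racemization up to then, running from right-handed to left-handed substrate, is 0.424%.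

The numbers in the tables are calculated for an exercise; the scatter is artificial.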